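**Strategy.** Ring C (O1–C2–C3–C4–C4a–C8a) is read as the benzo-fused adduct of an aryl aldehyde with an "aromatic Danishefsky diene": the enol silane of a 2-fluoroaryl methyl ketone, in which the ring-A bond C4a=C8a links the C4 ketone to a fluorine-bearing C8a. In one flask a catalytic enantioselective Mukaiyama aldol forms C2–C3 and sets C2, and fluoride-relayed desilylation lets the C2 oxygen displace that fluorine (O1–C8a); O1 is thus the aldehyde oxygen. The precursors are a protected 3-prenyl-4-hydroxybenzaldehyde and a fluororesorcinol-derived enol silane whose 5-O-prenyl ether serves as protecting group and is later relayed to C8 by a Claisen–Cope shift.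

Key step: step 7

Remark (assumption): the (R)-tryptophan antipode of the oxazaborolidinone is taken to direct the enol silane to the Si face of aldehyde 8, which gives 2S; should a test run show the opposite sense, the (S)-tryptophan catalyst is used with no other change.

Step 1
Reactants: 1 5-fluororesorcinol
Product: 2 1-(2-fluoro-4,6-dihydroxyphenyl)ethanone
Conditions: AcOH (1.2 equiv), BF3·OEt2 (as solvent), 90 °C; then H2O
Reagents that add atoms: acetic acid, CC(=O)O
Why: Friedel–Crafts (Nencki-type) acylation in which the two hydroxyls direct the acyl group para to one OH and ortho to the other, as in the acylation of resorcinol and orcinol, the site between the hydroxyls being disfavoured.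

Step 2
Reactants: 2 1-(2-fluoro-4,6-dihydroxyphenyl)ethanone
Product: 3 1-[2-fluoro-6-hydroxy-4-(methoxymethoxy)phenyl]ethanone
Conditions: MOMCl (1.05 equiv), iPr2NEt, CH2Cl2, 0 °C
Reagents that add atoms: chloromethyl methyl ether (MOMCl), COCCl
Why: Williamson-type O-alkylation that should take place at the 4-hydroxyl only, since the 6-hydroxyl is hydrogen-bonded to the ketone and is the less acidic of the two.

Step 3
Reactants: 3 1-[2-fluoro-6-hydroxy-4-(methoxymethoxy)phenyl]ethanone
Product: 4 1-[2-fluoro-4-(methoxymethoxy)-6-(3-methylbut-2-enyloxy)phenyl]ethanone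
Conditions: prenyl bromide, K2CO3, DMF, 40 °C
Reagents that add atoms: prenyl bromide (1-bromo-3-methylbut-2-ene), CC(C)=CCBr
Why: Williamson etherification of the remaining chelated phenol with K2CO3 in a dipolar aprotic solvent, conditions that favour O- over C-alkylation and leave the aryl fluoride untouched.

Step 4
Reactants: 4 1-[2-fluoro-4-(methoxymethoxy)-6-(3-methylbut-2-enyloxy)phenyl]ethanone
Product: 5 {1-[2-fluoro-4-(methoxymethoxy)-6-(3-methylbut-2-enyloxy)phenyl]ethenyloxy}trimethylsilane
Conditions: LiN(SiMe3)2, THF, −78 °C; then Me3SiCl, −78 → 0 °C; non-aqueous work-up, used crude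
Reagents that add atoms: chlorotrimethylsilane, C[Si](C)(C)Cl
Why: Kinetic deprotonation of the methyl ketone (the only enolisable site) and O-silylation of the lithium enolate should give the enol silane, LiN(SiMe3)2 being too weak a base to metalate the arene next to fluorine.

Step 5
Reactants: 6 4-hydroxybenzaldehyde
Product: 7 4-hydroxy-3-(3-methylbut-2-enyl)benzaldehyde
Conditions: prenyl bromide, KOH (10% aq), rt
Reagents that add atoms: prenyl bromide (1-bromo-3-methylbut-2-ene), CC(C)=CCBr
Why: Direct ortho C-prenylation of the ambident phenoxide in water, where hydrogen bonding shields oxygen and the blocked para position leaves only the ortho carbon, followed by tautomerisation back to the phenol; O-alkylation and double alkylation are expected side paths and are removed by chromatography.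

Step 6
Reactants: 7 4-hydroxy-3-(3-methylbut-2-enyl)benzaldehyde
Product: 8 4-(methoxymethoxy)-3-(3-methylbut-2-enyl)benzaldehyde
Conditions: MOMCl, iPr2NEt, CH2Cl2, 0 °C → rt
Reagents that add atoms: chloromethyl methyl ether (MOMCl), COCCl
Why: Acetal-forming O-alkylation of the phenol masks the acidic OH before the Lewis acid and fluoride stages.

Step 7
Reactants: 5 {1-[2-fluoro-4-(methoxymethoxy)-6-(3-methylbut-2-enyloxy)phenyl]ethenyloxy}trimethylsilane (1.0 equiv); 8 4-(methoxymethoxy)-3-(3-methylbut-2-enyl)benzaldehyde (1.1 equiv)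
Product: 10 (2S)-7-(methoxymethoxy)-2-[4-(methoxymethoxy)-3-(3-methylbut-2-enyl)phenyl]-5-(3-methylbut-2-enyloxy)-2,3-dihydro-4H-chromen-4-one, via trimethylsilyl aldol ether 9 (not isolated)
Conditions: (R)-2-butyl-4-(indol-3-ylmethyl)-3-tosyl-1,3,2-oxazaborolidin-5-one (20 mol%), EtCN, −78 °C; then Bu4N[Ph3SiF2] (0.5 equiv), THF, −78 → −20 °C; pH 7 buffer
Reagents that add atoms: none
Why: A boron-catalysed Mukaiyama aldol joins the CH2 terminus of enol silane 5 to the carbonyl carbon of 8 (C3–C2) with transfer of the silyl group to the new alkoxide (9), and fluoride then unmasks that alkoxide, which adds to the fluorine-bearing C8a ortho to the C4 ketone and expels fluoride (SNAr, O1–C8a), the expelled fluoride desilylating the next molecule of 9. The closest known reactions are the oxazaborolidinone-catalysed aldol–cyclisation route from Danishefsky-type dienes and aldehydes to dihydropyranones, of which this is the benzo-fused case with fluoride in place of methoxide as leaving group, and the fluoride-catalysed etherification of silyl ethers with carbonyl-activated aryl fluorides. Ring C closes by addition–elimination through a Meisenheimer intermediate, formally a 6-endo-trig attack of oxygen on the vinylogous acyl fluoride F–C8a=C4a–C4=O. C2 is set in the aldol stage by the chiral oxazaborolidinone, which exposes the Si face of the bound aldehyde, and it is not touched afterwards because the C2–O bond is never broken. The step needs ring closure to outrun retro-aldol cleavage and β-elimination of the aldolate, which the ortho-carbonyl activation, the unhindered C8a (C8 still bears hydrogen), the non-basic fluoride source and the low standing concentration of alkoxide are meant to secure. Site selectivity on ring A follows from fluoride being by far the best nucleofuge there, the prenyl ether on the other ortho carbon being a much poorer one.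

Step 8
Reactants: 10 (2S)-7-(methoxymethoxy)-2-[4-(methoxymethoxy)-3-(3-methylbut-2-enyl)phenyl]-5-(3-methylbut-2-enyloxy)-2,3-dihydro-4H-chromen-4-one
Product: 12 (2S)-5-hydroxy-7-(methoxymethoxy)-2-[4-(methoxymethoxy)-3-(3-methylbut-2-enyl)phenyl]-8-(3-methylbut-2-enyl)-2,3-dihydro-4H-chromen-4-one, via ortho-dienone 11 (not isolated)
Conditions: Eu(fod)3 (10 mol%), NaHCO3, PhCl, 85 °C
Reagents that add atoms: none
Why: Para-Claisen–Cope sequence promoted by Eu(fod)3, a trivalent europium chelator of the C4 carbonyl and the 5-oxygen, in which the aromatic Claisen shift places the inverted allyl unit on C6 (C4a is blocked) to give dienone 11, a Cope shift moves it on to C8 with the prenyl connectivity restored, and enolisation gives the 5-phenol, no bond at C2 being involved so that the 2S centre is carried through.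

Step 9
Reactants: 12 (2S)-5-hydroxy-7-(methoxymethoxy)-2-[4-(methoxymethoxy)-3-(3-methylbut-2-enyl)phenyl]-8-(3-methylbut-2-enyl)-2,3-dihydro-4H-chromen-4-one
Product: 13 Euchrestaflavanone A, (2S)-5,7-dihydroxy-2-[4-hydroxy-3-(3-methylbut-2-enyl)phenyl]-8-(3-methylbut-2-enyl)-2,3-dihydro-4H-chromen-4-one
Conditions: HCl (3 M aq), MeOH, 40 °C
Reagents that add atoms: none
Why: Acid-catalysed methanolysis of the two methoxymethyl acetals (acetal exchange to dimethoxymethane) under conditions mild enough that the prenyl groups should stay unhydrated and uncyclised, C2 not being epimerisable under acid.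

**Compound list**

1 | 5-fluororesorcinol (5-fluorobenzene-1,3-diol) | Oc1cc(O)cc(F)c1 | starting material
2 | 1-(2-fluoro-4,6-dihydroxyphenyl)ethanone | CC(=O)c1c(O)cc(O)cc1F | intermediate
3 | 1-[2-fluoro-6-hydroxy-4-(methoxymethoxy)phenyl]ethanone | CC(=O)c1c(O)cc(OCOC)cc1F | intermediate
4 | 1-[2-fluoro-4-(methoxymethoxy)-6-(3-methylbut-2-enyloxy)phenyl]ethanone | CC(=O)c1c(OCC=C(C)C)cc(OCOC)cc1F | intermediate
5 | {1-[2-fluoro-4-(methoxymethoxy)-6-(3-methylbut-2-enyloxy)phenyl]ethenyloxy}trimethylsilane | C=C(O[Si](C)(C)C)c1c(OCC=C(C)C)cc(OCOC)cc1F | intermediate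
6 | 4-hydroxybenzaldehyde | O=Cc1ccc(O)cc1 | starting material
7 | 4-hydroxy-3-(3-methylbut-2-enyl)benzaldehyde | CC(C)=CCc1cc(C=O)ccc1O | intermediate
8 | 4-(methoxymethoxy)-3-(3-methylbut-2-enyl)benzaldehyde | CC(C)=CCc1cc(C=O)ccc1OCOC | intermediate
9 | (3S)-1-[2-fluoro-4-(methoxymethoxy)-6-(3-methylbut-2-enyloxy)phenyl]-3-[4-(methoxymethoxy)-3-(3-methylbut-2-enyl)phenyl]-3-(trimethylsilyloxy)propan-1-one | CC(C)=CCc1cc([C@@H](O[Si](C)(C)C)CC(=O)c2c(OCC=C(C)C)cc(OCOC)cc2F)ccc1OCOC | intermediate (not isolated)
10 | (2S)-7-(methoxymethoxy)-2-[4-(methoxymethoxy)-3-(3-methylbut-2-enyl)phenyl]-5-(3-methylbut-2-enyloxy)-2,3-dihydro-4H-chromen-4-one | CC(C)=CCc1cc([C@@H]2CC(=O)c3c(OCC=C(C)C)cc(OCOC)cc3O2)ccc1OCOC | intermediate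
11 | (2S)-7-(methoxymethoxy)-2-[4-(methoxymethoxy)-3-(3-methylbut-2-enyl)phenyl]-6-(2-methylbut-3-en-2-yl)-2,3-dihydro-4H-chromene-4,5(6H)-dione (either configuration at C6) | CC(C)=CCc1cc([C@@H]2CC(=O)C3=C(O2)C=C(OCOC)C(C(C)(C)C=C)C3=O)ccc1OCOC | intermediate (not isolated)
12 | (2S)-5-hydroxy-7-(methoxymethoxy)-2-[4-(methoxymethoxy)-3-(3-methylbut-2-enyl)phenyl]-8-(3-methylbut-2-enyl)-2,3-dihydro-4H-chromen-4-one | CC(C)=CCc1cc([C@@H]2CC(=O)c3c(O)cc(OCOC)c(CC=C(C)C)c3O2)ccc1OCOC | intermediate
13 | Euchrestaflavanone A | CC(C)=CCc1cc([C@@H]2CC(=O)c3c(O)cc(O)c(CC=C(C)C)c3O2)ccc1O | target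

**Step count and risks**

Total steps: 9. Longest linear sequence: 7 (steps 1, 2, 3, 4, 7, 8, 9).

Step 7. The unmasked alkoxide may undergo retro-aldol cleavage and recombination before it closes the ring, which would erode the enantiopurity, or the aldolate may be lost by β-elimination. The fallback sets out from 5 and 8 and comes back at 10. The aldol stage alone is run (same oxazaborolidinone, or SiCl4 with a chiral bisphosphoramide) and worked up with dilute acid to give the isolated (3S)-3-hydroxy ketone F1. NaBH4 in MeOH then reduces the ketone to the 1,3-diol F2 (either configuration at the new carbinol), which removes both the retro-aldol and the elimination pathway. KOtBu in DMF at 60–80 °C should close ring C by SNAr of the benzylic alkoxide on the now unactivated fluoroarene to give the (2S)-flavan-4-ol F3; only the C2 oxygen can reach C8a in a six-membered transition state. Dess–Martin periodinane in CH2Cl2 returns the ketone, 10.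

Step 8. The ortho-dienone may enolise before the Cope shift, leaving the allyl unit at C6 in inverted form, and prolonged heating with a Lewis acid may allow slow opening and reclosure of ring C at C2. The fallback sets out from 4 (with 8) and comes back at 13; it moves the rearrangement ahead of the key step, where no stereocentre is at stake. Ketone 4 is rearranged (Eu(fod)3 in PhCl, or N,N-diethylaniline at 200 °C) to 1-[2-fluoro-6-hydroxy-4-(methoxymethoxy)-3-(3-methylbut-2-enyl)phenyl]ethanone F4. MOMCl and iPr2NEt give the bis(methoxymethyl) ether F5, and LiN(SiMe3)2 with Me3SiCl gives the enol silane F6. The conditions of step 7 with 8 should then give, through the silyl aldol ether F7 (not isolated), the fully protected (2S)-8-prenylflavanone F8. HCl in MeOH as in step 9 gives 13.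

Step 9. Acid may induce cyclisation of a prenyl group onto the neighbouring freed phenol, or hydration of the alkene, during acetal cleavage. The fallback sets out from 12 and comes back at 13; it replaces protic solvolysis by trans-protection. Me3SiOTf and 2,2'-bipyridyl in CH2Cl2 at 0 °C should convert the aryl methoxymethyl ethers into aryl silyl ethers (the 5-hydroxyl is silylated as well) to give the tris(trimethylsilyl) ether F9. Brief methanolysis at rt under neutral conditions then frees 13.

**Further compounds**

F1 | step 7 | (3S)-1-[2-fluoro-4-(methoxymethoxy)-6-(3-methylbut-2-enyloxy)phenyl]-3-hydroxy-3-[4-(methoxymethoxy)-3-(3-methylbut-2-enyl)phenyl]propan-1-one | CC(C)=CCc1cc([C@@H](O)CC(=O)c2c(OCC=C(C)C)cc(OCOC)cc2F)ccc1OCOC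
F2 | step 7 | (1S)-3-[2-fluoro-4-(methoxymethoxy)-6-(3-methylbut-2-enyloxy)phenyl]-1-[4-(methoxymethoxy)-3-(3-methylbut-2-enyl)phenyl]propane-1,3-diol (either configuration at C3) | CC(C)=CCc1cc([C@@H](O)CC(O)c2c(OCC=C(C)C)cc(OCOC)cc2F)ccc1OCOC
F3 | step 7 | (2S)-7-(methoxymethoxy)-2-[4-(methoxymethoxy)-3-(3-methylbut-2-enyl)phenyl]-5-(3-methylbut-2-enyloxy)-3,4-dihydro-2H-chromen-4-ol (either configuration at C4) | CC(C)=CCc1cc([C@@H]2CC(O)c3c(OCC=C(C)C)cc(OCOC)cc3O2)ccc1OCOC
F4 | step 8 | 1-[2-fluoro-6-hydroxy-4-(methoxymethoxy)-3-(3-methylbut-2-enyl)phenyl]ethanone | CC(=O)c1c(O)cc(OCOC)c(CC=C(C)C)c1F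
F5 | step 8 | 1-[2-fluoro-4,6-bis(methoxymethoxy)-3-(3-methylbut-2-enyl)phenyl]ethanone | CC(=O)c1c(OCOC)cc(OCOC)c(CC=C(C)C)c1F
F6 | step 8 | {1-[2-fluoro-4,6-bis(methoxymethoxy)-3-(3-methylbut-2-enyl)phenyl]ethenyloxy}trimethylsilane | C=C(O[Si](C)(C)C)c1c(OCOC)cc(OCOC)c(CC=C(C)C)c1F
F7 | step 8 | (3S)-1-[2-fluoro-4,6-bis(methoxymethoxy)-3-(3-methylbut-2-enyl)phenyl]-3-[4-(methoxymethoxy)-3-(3-methylbut-2-enyl)phenyl]-3-(trimethylsilyloxy)propan-1-one | CC(C)=CCc1cc([C@@H](O[Si](C)(C)C)CC(=O)c2c(OCOC)cc(OCOC)c(CC=C(C)C)c2F)ccc1OCOC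
F8 | step 8 | (2S)-5,7-bis(methoxymethoxy)-2-[4-(methoxymethoxy)-3-(3-methylbut-2-enyl)phenyl]-8-(3-methylbut-2-enyl)-2,3-dihydro-4H-chromen-4-one | CC(C)=CCc1cc([C@@H]2CC(=O)c3c(OCOC)cc(OCOC)c(CC=C(C)C)c3O2)ccc1OCOC
F9 | step 9 | (2S)-8-(3-methylbut-2-enyl)-2-[3-(3-methylbut-2-enyl)-4-(trimethylsilyloxy)phenyl]-5,7-bis(trimethylsilyloxy)-2,3-dihydro-4H-chromen-4-one | CC(C)=CCc1cc([C@@H]2CC(=O)c3c(O[Si](C)(C)C)cc(O[Si](C)(C)C)c(CC=C(C)C)c3O2)ccc1O[Si](C)(C)C
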